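Late times came first: 6.0 min lies past Monday's last reading at 80.0 s, so I wanted a quantity from which the clock has dropped out.

- Monday's: starting material 0.075 M; run made earlier
- flask: starting material 0.050 M; time 6.0 min

Monday's run (percent of the starting material charged)

| time / s | target / % | isomer of the product / % | starting material / % |
|---|---|---|---|
| 10.0 | 16 | 9 | 61 |
| 12.0 | 21 | 9 | 54 |
| 20.0 | 27 | 13 | 38 |
| 30.0 | 33 | 18 | 28 |
| 50.0 | 46 | 18 | 19 |
| 80.0 | 48 | 26 | 4 |

(readings scatter by 2 percentage points)

- a reading or a percentage of target counts all its forms, free or not
- a reading of starting material is of its free form alone

- share of target in target plus isomer of the product at 0.30 s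
- share of target in target plus isomer of the product at 6.0 min
- which of target and isomer of the product there is more of at 6.0 min

I divided the rate of gain of target by that of isomer of the product: while that ratio holds, two amounts that both start from nothing keep it and time disappears. Monday's share of target was 64.0 % at the first reading and 64.9 % at the last, while starting material fell from 61 % to 4 % of the charge. So I summed the target readings and divided by the summed target and isomer readings, which gave the pooled share 67.3 %. But in Monday's run at 30.0 s the three readings add up to 79.0 % of the charge, so the share gave me the split, not the amount. Monday's run also had one charge, 0.075 M, against 0.050 M here, so carrying the share over assumed that both routes answer the charge alike. For the new flask I committed to 67.3 % at both times, with target ahead.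

The forecast gave 67 % at 0.30 s, 66 % at 6.0 min and target ahead, judging that the share “holds steady with no trend”.

The flask gave 64.7 % at 0.30 s and 65.8 % at 6.0 min, with target ahead at 56.1 % of the charge against 29.1 % at that later time.

    2 starting material → homo dimer (k = 0.0110 M⁻¹ s⁻¹)
    starting material ⇌ target (K = 11.0, k = 0.0220 s⁻¹)
    starting material + target ⇌ idle adduct, settled at all times (K = 47.0 M⁻¹)
    starting material ⇌ isomer of the product (K = 6.00, k = 0.0120 s⁻¹)
    starting material ⇌ third isomer (K = 0.610, k = 1.60 × 10⁻⁴ s⁻¹)
    starting material + target → side product (k = 0.0230 M⁻¹ s⁻¹)

Kinetic and thermodynamic control ask for the same split here: 1.83 from the forward constants of target over isomer of the product, 1.83 from the equilibrium constants. On this flask at 6.0 min, the pooled share of the two products' 85.2 % of the charge gives 57.3 % as target. The neighbouring flask, charged with 0.020 M and otherwise the same, held 89.6 % of its charge in the two products at 6.00 min, so the pooled share gives 60.3 % as target. Its share at that time was 65.3 %, and its target, bound forms counted, stood at 58.5 %.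

(The runs are calculated with made-up constants, and the scatter is random.)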